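**Plan**
- Retrosynthesis: the exocyclic C5=CBr2 bond goes back to a lactol (C5–OH, CHBr2), the two exocyclic bromines to a methyl group, and the lactone O1–C5 bond to a cis keto acid. C3–C4 and C4–C5 are then cut together, so that C4 with its bromine leaves as dibromocarbene and ethyl 2-butylacetoacetate remains.
- Enabling feature: C4 of the furanone ring carries only Br and two ring-carbon neighbours (C3 with the butyl chain, C5 with the dibromomethylidene). It is therefore a one-carbon CBr unit lying between the α-carbon and the ketone carbon of a 2-butylacetoacetate.
- Forward: O-silylation; insertion of C4, which joins the C3–C4–C5 chain in one operation with no ring yet; ester cleavage, which closes the only ring at O1–C5 as a lactol; dibromination of the C5 methyl group; dehydration to the dibromomethylidene.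
- Stereochemistry: the target has no stereocentre and its exocyclic alkene bears two identical bromines, so nothing has to be controlled. The lactol centre formed on the way is racemic and is destroyed in the last step.

Key step: step 2

Assumption: the target is achiral, so its constitution alone defines it; the enol ether and the bromo enoate are drawn as one geometric isomer each, and any other isomer is carried forward because both converge at the lactol.

**Route**

Step 1
Reactants: 1 ethyl 2-butyl-3-oxobutanoate (ethyl 2-butylacetoacetate, racemic); 2 tert-butyldimethylsilyl trifluoromethanesulfonate (TBSOTf)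
Product: 3 ethyl (Z)-2-butyl-3-[(tert-butyldimethylsilyl)oxy]but-2-enoate (silyloxy and ester cis)
Conditions: 2 (1.2 equiv), Et3N (1.5 equiv), CH2Cl2, 0 °C → rt
Reagents that add atoms: tert-butyldimethylsilyl trifluoromethanesulfonate (2), CC(C)(C)[Si](C)(C)OS(=O)(=O)C(F)(F)F
Why: Soft enolisation of the β-keto ester by triethylamine and O-silylation by the hard silyl triflate is the standard route to β-keto ester silyl enol ethers, and TBS is chosen over TMS so that the enol ether withstands tert-butoxide in step 2.

Step 2
Reactants: 3 ethyl (Z)-2-butyl-3-[(tert-butyldimethylsilyl)oxy]but-2-enoate; 4 bromoform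
Product: 6 ethyl (E)-3-bromo-2-butyl-4-oxopent-2-enoate (acetyl and ester cis), via silyloxy-dibromocyclopropane 5 (not isolated)
Conditions: 4 (2.0 equiv), KOtBu (1.8 equiv, portionwise), pentane, −30 → 0 °C; filter; then PhMe, 60 °C
Reagents that add atoms: bromoform (4), BrC(Br)Br
Why: Proposed new method: tert-butoxide converts bromoform into dibromocarbene (Doering–Hoffmann α-elimination), which adds in a (2+1) cheletropic step to the enol ether double bond of 3, bonding first to the nucleophilic ester-bearing carbon (future C3) and then to the oxygenated carbon (future C5), so that C3–C4 and C4–C5 arise together in cyclopropane 5. On warming, the ring bond between the two former alkene carbons breaks, because it alone is flanked by the silyloxy donor and the ester acceptor (oxocarbenium/ester-enolate zwitterion, or equivalently bromide-assisted disrotatory cyclopropyl-to-allyl opening), bromide leaves from C4 and the silyl group is transferred to bromide, giving the C3=C4 alkene conjugated to both carbonyls. The closest known reaction types are dihalocarbene addition to ketone silyl enol ethers with ring opening to α-halo enones and the zinc-carbenoid chain extension of β-keto esters to γ-keto esters; the ester-bearing tetrasubstituted enol ether is the untested element. No ring of the target closes here (the three-membered ring is transient) and no stereocentre survives, 5 being racemic and consumed. Chemoselectivity for carbene addition over base-induced desilylation is secured by the TBS group, the insoluble base in pentane and bromoform kept in excess over base, and regioselective ring cleavage by the donor–acceptor substitution; the alkene geometry of 6 need not be controlled, since both isomers converge once the ester is cleaved in step 3.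

Step 3
Reactants: 6 ethyl (E)-3-bromo-2-butyl-4-oxopent-2-enoate
Product: 8 racemic 4-bromo-3-butyl-5-hydroxy-5-methylfuran-2(5H)-one (lactol), via keto acid 7 (not isolated)
Conditions: 48% aq. HBr, AcOH, 90 °C
Reagents that add atoms: water, O
Why: Acid-catalysed ester hydrolysis gives keto acid 7, whose cis acetyl and carboxyl groups close by ring–chain tautomerism (5-exo-trig addition of the carboxyl oxygen to the ketone) to the pseudo-acid lactol, while any Z isomer should equilibrate by reversible conjugate addition–elimination of HBr, bromide being the only nucleophile so that halide exchange is degenerate.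

Step 4
Reactants: 8 racemic 4-bromo-3-butyl-5-hydroxy-5-methylfuran-2(5H)-one; 9 bromine
Product: 11 racemic 4-bromo-3-butyl-5-(dibromomethyl)-5-hydroxyfuran-2(5H)-one (lactol), via bromomethyl lactol 10 (not isolated)
Conditions: 9 (2.2 equiv), HBr (cat.), AcOH, 60 °C, dark
Reagents that add atoms: bromine (9), BrBr
Why: Acid-catalysed α-bromination of a methyl ketone, reached through the open keto-acid tautomer and able to enolise only towards CH3 because the other α-carbon is vinylic, should run twice at the same carbon as in the side-chain bromination of γ-keto acids and their pseudo-acids, while the electron-poor tetrasubstituted ring alkene is inert to bromine and darkness suppresses radical bromination of the allylic butyl CH2.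

Step 5
Reactants: 11 racemic 4-bromo-3-butyl-5-(dibromomethyl)-5-hydroxyfuran-2(5H)-one
Product: 12 4-bromo-3-butyl-5-(dibromomethylidene)furan-2(5H)-one (target)
Conditions: conc. H2SO4, 100 °C, 20 min; then ice
Reagents that add atoms: none
Why: Ionisation of the lactol hydroxyl in concentrated sulfuric acid and loss of the CHBr2 proton (E1 dehydration of a pseudo-acid to the enol lactone) follows the classical sulfuric acid cyclodehydration of brominated 4-oxo acids to 5-(halomethylidene)furanones, and the two identical bromines exclude any alkene isomer.

**Compound list**
1 | ethyl 2-butyl-3-oxobutanoate (ethyl 2-butylacetoacetate, racemic) | CCCCC(C(C)=O)C(=O)OCC | starting material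
2 | tert-butyldimethylsilyl trifluoromethanesulfonate | CC(C)(C)[Si](C)(C)OS(=O)(=O)C(F)(F)F | starting material
3 | ethyl (Z)-2-butyl-3-[(tert-butyldimethylsilyl)oxy]but-2-enoate | CCCC/C(C(=O)OCC)=C(\C)O[Si](C)(C)C(C)(C)C | intermediate
4 | bromoform | BrC(Br)Br | starting material
5 | ethyl 2,2-dibromo-1-butyl-3-[(tert-butyldimethylsilyl)oxy]-3-methylcyclopropane-1-carboxylate (racemic, ester and silyloxy cis; not isolated) | CCCC[C@]1(C(=O)OCC)C(Br)(Br)[C@@]1(C)O[Si](C)(C)C(C)(C)C | intermediate
6 | ethyl (E)-3-bromo-2-butyl-4-oxopent-2-enoate | CCCC/C(C(=O)OCC)=C(\Br)C(C)=O | intermediate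
7 | (E)-3-bromo-2-butyl-4-oxopent-2-enoic acid (not isolated) | CCCC/C(C(=O)O)=C(\Br)C(C)=O | intermediate
8 | 4-bromo-3-butyl-5-hydroxy-5-methylfuran-2(5H)-one (racemic) | CCCCC1=C(Br)C(C)(O)OC1=O | intermediate
9 | bromine | BrBr | starting material
10 | 4-bromo-5-(bromomethyl)-3-butyl-5-hydroxyfuran-2(5H)-one (racemic; not isolated) | CCCCC1=C(Br)C(O)(CBr)OC1=O | intermediate
11 | 4-bromo-3-butyl-5-(dibromomethyl)-5-hydroxyfuran-2(5H)-one (racemic) | CCCCC1=C(Br)C(O)(C(Br)Br)OC1=O | intermediate
12 | 4-bromo-3-butyl-5-(dibromomethylidene)furan-2(5H)-one | CCCCC1=C(Br)C(=C(Br)Br)OC1=O | target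

**Step count**
Total steps: 5. Longest linear sequence: 5 steps, from 1 to 12.

**Steps most likely to fail**

Step 2 (proposed new method). tert-Butoxide may strip the silyl group before the carbene adds, the ester-deactivated tetrasubstituted alkene may add the carbene too slowly, or base may attack the β-bromo enoate once it forms. The fallback sets out from 1 and rejoins the route at 12, using only known chemistry. Zinc-carbenoid chain extension of 1 (Et2Zn, CH2I2, CH2Cl2, 0 °C → rt) inserts CH2 between the α-carbon and the ketone carbon and should give ethyl 2-butyl-4-oxopentanoate F1. Saponification (LiOH, THF/H2O, then HCl) gives 2-butyl-4-oxopentanoic acid F2. Bromination with excess bromine (CHCl3, cat. HBr) gives 3,5,5-tribromo-2-butyl-4-oxopentanoic acid F3. Hot concentrated sulfuric acid (100–110 °C) then effects cyclodehydration with dehydrogenation of the ring to 12, the classical end-game for this furanone class.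

Step 4. Bromination may stray to the allylic butyl CH2 (radical pathway or extended dienol of the open enone), or the second bromination of the masked ketone may stall. The fallback sets out from 8 and rejoins at 12, bypassing 11 and step 5. Dehydration of 8 (P2O5, CH2Cl2, reflux) gives 4-bromo-3-butyl-5-methylidenefuran-2(5H)-one F4. Bromine adds only to its electron-rich exocyclic enol-lactone alkene (CH2Cl2, 0 °C) to give 4,5-dibromo-5-(bromomethyl)-3-butylfuran-2(5H)-one F5. DBU removes HBr to give (Z)-4-bromo-5-(bromomethylidene)-3-butylfuran-2(5H)-one F6. A second bromine addition gives 4,5-dibromo-3-butyl-5-(dibromomethyl)furan-2(5H)-one F7, and a second DBU dehydrobromination gives 12.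

Step 5. Ionisation of the lactol may be too slow because the cation is destabilised by CHBr2 and the bromo-butenolide, so that charring in hot acid outruns dehydration. The fallback sets out from 11 and rejoins at 12. Thionyl chloride with catalytic DMF converts the pseudo-acid into its cyclic pseudo-chloride, 4-bromo-3-butyl-5-chloro-5-(dibromomethyl)furan-2(5H)-one F8, as is known for mucohalic and 2-acylbenzoic acids. Triethylamine or DBU (CH2Cl2, 0 °C) then removes HCl in a base-mediated elimination to give 12.

**Further compounds**
F1 | step 2 | ethyl 2-butyl-4-oxopentanoate | CCCCC(CC(C)=O)C(=O)OCC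
F2 | step 2 | 2-butyl-4-oxopentanoic acid | CCCCC(CC(C)=O)C(=O)O
F3 | step 2 | 3,5,5-tribromo-2-butyl-4-oxopentanoic acid | CCCCC(C(Br)C(=O)C(Br)Br)C(=O)O
F4 | step 4 | 4-bromo-3-butyl-5-methylidenefuran-2(5H)-one | CCCCC1=C(Br)C(=C)OC1=O
F5 | step 4 | 4,5-dibromo-5-(bromomethyl)-3-butylfuran-2(5H)-one | CCCCC1=C(Br)C(Br)(CBr)OC1=O
F6 | step 4 | (Z)-4-bromo-5-(bromomethylidene)-3-butylfuran-2(5H)-one | CCCCC1=C(Br)/C(=C/Br)OC1=O
F7 | step 4 | 4,5-dibromo-3-butyl-5-(dibromomethyl)furan-2(5H)-one | CCCCC1=C(Br)C(Br)(C(Br)Br)OC1=O
F8 | step 5 | 4-bromo-3-butyl-5-chloro-5-(dibromomethyl)furan-2(5H)-one | CCCCC1=C(Br)C(Cl)(C(Br)Br)OC1=O
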